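Maple is charged with less reagent than substrate, elm with more, and the reckoning below follows that difference.

| setting | beta | alpha | maple | elm |
|---|---|---|---|---|
| substrate | 39 mM | 39 mM | 39 mM | 39 mM |
| reagent | 41 mM | 110 mM | 31.0 mM | 78.0 mM |
| remark | run made earlier | run made earlier |  |  |
| time |  |  | 10 h | 10 h |

| run | time / h | target / % | over-reaction product / % | substrate / % | isomer of the product / % |
|---|---|---|---|---|---|
| beta | 0.417 | 16 | 0 | 77 | 7 |
| beta | 0.667 | 27 | 1 | 70 | 5 |
| beta | 1.00 | 29 | 2 | 65 | 7 |
| beta | 1.33 | 24 | 1 | 61 | 12 |
| beta | 2.00 | 27 | 7 | 57 | 10 |
| beta | 3.00 | 26 | 7 | 57 | 18 |
| beta | 5.00 | 23 | 12 | 47 | 22 |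
| alpha | 0.417 | 42 | 1 | 48 | 8 |
| alpha | 0.667 | 49 | 1 | 39 | 8 |
| alpha | 1.00 | 49 | 7 | 34 | 15 |
| alpha | 1.33 | 47 | 5 | 32 | 13 |
| alpha | 2.00 | 43 | 11 | 30 | 18 |
| alpha | 3.00 | 36 | 10 | 26 | 26 |
| alpha | 5.00 | 26 | 20 | 16 | 31 |

(each reading ± 2 percentage points)

1. which of these there is most of at the end, counted by the substrate in it, maple (substrate / target / over-reaction product / isomer of the product)
2. which of these there is most of at the end, counted by the substrate in it, elm (substrate / target / over-reaction product / isomer of the product)
3. how much there is at the end of the one of these that leads, in percent of the substrate charged: maple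
4. how much there is at the end of the one of these that leads, in percent of the substrate charged: elm

- the numbers in the tables scatter by 2 percentage points (one standard deviation)

1. The bench rule for reagent in excess is pseudo-first-order: free reagent is counted as constant at its charge. Its border is the cover, reagent charge over substrate charge: 0.795 in maple, 2.00 in elm. Each substrate lost is taken to bind one reagent. So free reagent, as a fraction of the substrate charge, is the cover minus the substrate fraction gone. Maple's cover lies below 1, so reagent is not in excess there and the rule is dropped.

2. Follow one molecule. Target over substrate, per unit of free reagent, reads 0.762 in beta and 0.676 in alpha at 2.00 h. Their mean is the hold, 0.719: the molecule's odds of sitting as target per unit of free reagent.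

3. The loss is isomer plus over-reaction product. Its rate is taken as proportional to substrate times free reagent, and target follows that same product through the hold. Between 1.00 h and 5.00 h, the constant reads 0.178 /h in beta and 0.138 /h in alpha, with mean 0.158 /h. At 5.00 h, the readings of the two runs together put isomer at 62.4% of the loss.

4. The loss is taken to climb exponentially toward the limiting charge, which is the cover in maple, where reagent is the limiting reagent, and the substrate charge in elm. The hold gives the substrate once target has formed and before any loss, and the hold again gives the final substrate from the loss.

5. In this reckoning, maple holds 72.7% substrate before any loss, and 42.1% of the charge is lost by 10 h. That leaves substrate at 48.2%, ahead of isomer at 26.3%.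

6. In this reckoning, elm holds 48.4% substrate before any loss, and 67.9% of the charge is lost by 10 h. Isomer leads at 42.3%, with substrate at 17.4%.

The forecast, holding that “the first step is a reversible equilibrium”, names substrate at 40% for maple, lower than this reckoning, and isomer of the product at 46% for elm, higher than this reckoning.

The flasks give substrate at 49.6% in maple and isomer of the product at 41.1% in elm.

    substrate + reagent ⇌ target (K = 18.0 /M, k = 0.00580 /M/s)
    substrate + reagent ⇌ isomer of the product (K = 140 /M, k = 7.90 × 10⁻⁴ /M/s)
    target → over-reaction product (k = 2.90 × 10⁻⁵ /s)

In maple at 10.0 h, the forward step from substrate to target runs 7.3 times the forward step to isomer, and free reagent stands at 0.291 of the substrate charge, so the hold gives target over substrate as 0.209 against 0.200 in the flask. In elm, with 17% of the substrate and 59% of the reagent left, each of its own charge, free reagent is 1.17 of the substrate charge, and the hold gives 0.845 against 0.822 in the flask.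

The runs stem from a simulated flask for substances that don't exist, noise included.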